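**Retrosynthetic overview**

1. Target 17 ⇐ octa-O-benzyl ether 16 by global hydrogenolysis.
2. 16 ⇐ bis(2H-chromene) 14 by double syn-hydroboration/oxidation; each C2 aryl relays its configuration to C3 (both units) and to C4 (upper unit).
3. 14 ⇐ acyclic tetraol 12 by one chiral-acid-catalysed double dehydrative cycloetherification. It forms the C2–O1 bond of pyran ring C (upper unit) first and of pyran ring F (lower unit) second; this is the only ring-forming step, all four benzene rings are bought.
4. 12 ⇐ aryllithium from bromo allylic alcohol 7 + 2'-hydroxychalcone 4; the 1,2-addition makes the interflavan C4–C6 bond as a tertiary carbinol.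
5. 4 and 7 ⇐ acetophenone 2 (from gallacetophenone 1) + 3,4-bis(benzyloxy)benzaldehyde 3 by Claisen–Schmidt condensation, with one ring bromination for the lower half.

Assumption: the sense of induction of the chiral acid in step 7 cannot be predicted; the acid is used as whichever antipode gives the (2S) chromene centres.

**Route**

Step 1
Reactants: 1 gallacetophenone
Product: 2 1-[3,4-bis(benzyloxy)-2-hydroxyphenyl]ethanone
Conditions: BnBr (2.1 equiv), K2CO3 (2.2 equiv), DMF, 25 °C, 16 h
Reagents that add atoms: benzyl bromide, BrCc1ccccc1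
Why: Williamson etherification; the 2-OH is hydrogen-bonded to the acetyl carbonyl and is the least nucleophilic, so the 3- and 4-phenols are benzylated selectively.

Step 2
Reactants: 2 1-[3,4-bis(benzyloxy)-2-hydroxyphenyl]ethanone; 3 3,4-bis(benzyloxy)benzaldehyde
Product: 4 (E)-2'-hydroxychalcone (upper-unit chalcone)
Conditions: KOH (50% aq, 6 equiv), EtOH/THF, 25 °C, 36 h; then cold 1 M HCl to pH 6
Reagents that add atoms: none
Why: Claisen–Schmidt aldol condensation of a methyl ketone with a non-enolisable aldehyde; E1cB dehydration gives the (E)-enone.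

Step 3
Reactants: 2 1-[3,4-bis(benzyloxy)-2-hydroxyphenyl]ethanone
Product: 5 1-[3,4-bis(benzyloxy)-5-bromo-2-hydroxyphenyl]ethanone
Conditions: NBS (1.05 equiv), MeCN, 0 → 25 °C, dark
Reagents that add atoms: N-bromosuccinimide, O=C1CCC(=O)N1Br
Why: electrophilic aromatic bromination; C5 is para to the free phenol, ortho to the 4-benzyloxy group and meta to the acetyl group, so it is the only strongly activated free position.

Step 4
Reactants: 5 1-[3,4-bis(benzyloxy)-5-bromo-2-hydroxyphenyl]ethanone; 3 3,4-bis(benzyloxy)benzaldehyde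
Product: 6 (E)-5'-bromo-2'-hydroxychalcone (lower-unit chalcone)
Conditions: KOH (50% aq, 6 equiv), EtOH/THF, 25 °C, 36 h; then cold 1 M HCl to pH 6
Reagents that add atoms: none
Why: Claisen–Schmidt condensation as in step 2; the aryl bromide is inert to aqueous KOH.

Step 5
Reactants: 6 (E)-5'-bromo-2'-hydroxychalcone
Product: 7 racemic (E)-allylic alcohol (2-hydroxyaryl cinnamyl carbinol)
Conditions: NaBH4 (2 equiv), THF/EtOH 1:1, 0 °C, 1 h; ice-cold aq NaHCO3, extraction with EtOAc/0.5% Et3N, concentration below 25 °C, crude used at once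
Reagents that add atoms: none
Why: borohydride 1,2-reduction of the aryl enone carbonyl under basic, cold conditions that keep the acid-labile carbinol uncyclised; its racemic centre is erased in step 7.

Step 6
Reactants: 7 racemic (E)-allylic alcohol; 4 (E)-2'-hydroxychalcone
Product: 12 acyclic tetraol (bis-carbinol bis-phenol), via dilithium salt 8 (not isolated), via trilithio species 9 (not isolated), via sodium phenoxide 10 (not isolated), via alkoxide adduct 11 (not isolated)
Conditions: 7 (1.15 equiv), MeLi (2.3 equiv), THF, −78 °C; t-BuLi (2.3 equiv), −78 °C, 20 min; add 10 [4 (1.0 equiv), NaH (1.05 equiv), THF, 0 °C], −78 → −30 °C, 2 h; H2O; filtration through Et3N-deactivated silica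
Reagents that add atoms: none
Why: bromine–lithium exchange on the O-metallated bromide followed by 1,2-addition of the aryllithium to a non-enolisable aryl vinyl ketone creates the future C4–C6 interflavan bond; both carbinol centres are left as mixtures because step 7 erases them.

Step 7
Reactants: 12 acyclic tetraol
Product: 14 (2S,2S)-bis(2H-chromene), via mono-chromene 13 (not isolated)
Conditions: 3,3'-bis(2,4,6-triisopropylphenyl)-1,1'-binaphthyl-2,2'-diyl N-triflylphosphoramide (10 mol%, enantiomer matched to the required 2S configuration), toluene (0.01 M), 4 Å MS, −78 → −50 °C, 24 h; Et3N at −78 °C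
Reagents that add atoms: none
Why: Proposed new method: an enantioconvergent double dehydrative cycloetherification in which one chiral N-triflylphosphoramide ionises both carbinols (the tertiary triaryl carbinol first, then the secondary one) to hydroxy-allyl cation/quinone-methide species that stay hydrogen-bonded through the ortho-phenol to the chiral anion, so that each phenol oxygen closes onto the distal, aryl-bearing allyl terminus (oxa-6π-type collapse of the contact ion pair) from one helical conformer and sets the (2S) C2–O1 centre of both pyran rings, the four carbinol stereoisomers of 12 converging because ionisation erases them; the closest known reaction type is the chiral Brønsted acid catalysed asymmetric intramolecular allylic etherification of simple 2-(1-hydroxy-1,3-diarylallyl)phenols to 2,4-diaryl-2H-chromenes, together with chiral phosphoric acid catalysis of ortho-quinone methides, neither shown for two ring closures in one substrate, for a secondary cinnamyl-type carbinol or for such easily ionised polyalkoxy arenes.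

Step 8
Reactants: 14 (2S,2S)-bis(2H-chromene)
Product: 16 octa-O-benzyl dimer, via bis(alkylborane) 15 (not isolated)
Conditions: BH3·THF (6 equiv), THF, 0 → 25 °C, 12 h; then 3 M NaOH, 30% H2O2, 0 → 25 °C
Reagents that add atoms: hydrogen peroxide, OO
Why: Brown syn-hydroboration–oxidation; borane adds to each chromene alkene from the face opposite its C2 aryl group with boron on C3, so H and OH end up cis, which gives 2,3-trans in both pyran rings and 3,4-trans (C4 aryl anti to OH) in ring C, and the oxidation retains configuration.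

Step 9
Reactants: 16 octa-O-benzyl dimer
Product: 17 target, mesquitol-(4α→6)-mesquitol
Conditions: H2 (1 atm), Pd(OH)2/C (20 wt%), THF/MeOH/H2O 20:20:1, 25 °C, 6 h; filtration under argon, lyophilisation
Reagents that add atoms: none
Why: catalytic hydrogenolysis of the eight benzyl ethers, the standard final step for benzylated flavan-3-ol oligomers; the interflavan bond and the cyclic C2–O1 ethers are not cleaved under these mild conditions.

**Stereochemical bookkeeping**

- Both C2 centres are set in step 7. C3 of both units and C4 of the upper unit are set in step 8. Nothing later touches them.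
- The descriptor at C2 changes from S (chromene 14) to R (16, 17) without a change in geometry, because C3 outranks the aryl group once it carries oxygen.
- The descriptor at C4 changes from S (16) to R (17) for the same reason: debenzylation reorders two aryl branches.
- Because two centres are set by the catalyst, a per-closure selectivity of 95:5 gives (S,S):(R,R) = 361:1. The two unlike diastereomers (about 9.5%) are removed by chromatography at 14 or 16.

**Compound list**

1 | gallacetophenone, 1-(2,3,4-trihydroxyphenyl)ethanone | CC(=O)c1ccc(O)c(O)c1O | starting material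

2 | 1-[3,4-bis(benzyloxy)-2-hydroxyphenyl]ethanone | CC(=O)c1ccc(OCc2ccccc2)c(OCc2ccccc2)c1O | intermediate

3 | 3,4-bis(benzyloxy)benzaldehyde | O=Cc1ccc(OCc2ccccc2)c(OCc2ccccc2)c1 | starting material

4 | (E)-1-[3,4-bis(benzyloxy)-2-hydroxyphenyl]-3-[3,4-bis(benzyloxy)phenyl]prop-2-en-1-one | O=C(/C=C/c1ccc(OCc2ccccc2)c(OCc2ccccc2)c1)c1ccc(OCc2ccccc2)c(OCc2ccccc2)c1O | intermediate

5 | 1-[3,4-bis(benzyloxy)-5-bromo-2-hydroxyphenyl]ethanone | CC(=O)c1cc(Br)c(OCc2ccccc2)c(OCc2ccccc2)c1O | intermediate

6 | (E)-1-[3,4-bis(benzyloxy)-5-bromo-2-hydroxyphenyl]-3-[3,4-bis(benzyloxy)phenyl]prop-2-en-1-one | O=C(/C=C/c1ccc(OCc2ccccc2)c(OCc2ccccc2)c1)c1cc(Br)c(OCc2ccccc2)c(OCc2ccccc2)c1O | intermediate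

7 | racemic (E)-1-[3,4-bis(benzyloxy)-5-bromo-2-hydroxyphenyl]-3-[3,4-bis(benzyloxy)phenyl]prop-2-en-1-ol | OC(/C=C/c1ccc(OCc2ccccc2)c(OCc2ccccc2)c1)c1cc(Br)c(OCc2ccccc2)c(OCc2ccccc2)c1O | intermediate

8 | dilithium alkoxide/phenoxide of 7 | [Li]OC(/C=C/c1ccc(OCc2ccccc2)c(OCc2ccccc2)c1)c1cc(Br)c(OCc2ccccc2)c(OCc2ccccc2)c1O[Li] | intermediate (not isolated)

9 | trilithio species: aryllithium at the former C–Br carbon of 8 | [Li]OC(/C=C/c1ccc(OCc2ccccc2)c(OCc2ccccc2)c1)c1cc([Li])c(OCc2ccccc2)c(OCc2ccccc2)c1O[Li] | intermediate (not isolated)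

10 | sodium phenoxide of chalcone 4 | O=C(/C=C/c1ccc(OCc2ccccc2)c(OCc2ccccc2)c1)c1ccc(OCc2ccccc2)c(OCc2ccccc2)c1O[Na] | intermediate (not isolated)

11 | tetra-metallated adduct (three O–Li, one O–Na) before quench | [Li]OC(/C=C/c1ccc(OCc2ccccc2)c(OCc2ccccc2)c1)(c1ccc(OCc2ccccc2)c(OCc2ccccc2)c1O[Na])c1cc(C(O[Li])/C=C/c2ccc(OCc3ccccc3)c(OCc3ccccc3)c2)c(O[Li])c(OCc2ccccc2)c1OCc2ccccc2 | intermediate (not isolated)

12 | (E)-1-[3,4-bis(benzyloxy)-2-hydroxyphenyl]-1-{2,3-bis(benzyloxy)-4-hydroxy-5-[(E)-3-(3,4-bis(benzyloxy)phenyl)-1-hydroxyprop-2-en-1-yl]phenyl}-3-[3,4-bis(benzyloxy)phenyl]prop-2-en-1-ol, mixture of the four stereoisomers at the two carbinol carbons | OC(/C=C/c1ccc(OCc2ccccc2)c(OCc2ccccc2)c1)(c1ccc(OCc2ccccc2)c(OCc2ccccc2)c1O)c1cc(C(O)/C=C/c2ccc(OCc3ccccc3)c(OCc3ccccc3)c2)c(O)c(OCc2ccccc2)c1OCc2ccccc2 | intermediate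

13 | 2,3-bis(benzyloxy)-4-{(2S)-7,8-bis(benzyloxy)-2-[3,4-bis(benzyloxy)phenyl]-2H-chromen-4-yl}-6-[(E)-3-(3,4-bis(benzyloxy)phenyl)-1-hydroxyprop-2-en-1-yl]phenol (ring C closed, ring F still open; carbinol centre mixed) | O(Cc5ccccc5)c1ccc([C@H]2Oc3c(ccc(OCc5ccccc5)c3OCc5ccccc5)C(c3cc(C(O)/C=C/c4ccc(OCc5ccccc5)c(OCc5ccccc5)c4)c(O)c(OCc5ccccc5)c3OCc5ccccc5)=C2)cc1OCc5ccccc5 | intermediate (not isolated)

14 | (2S)-7,8-bis(benzyloxy)-2-[3,4-bis(benzyloxy)phenyl]-4-{(2S)-7,8-bis(benzyloxy)-2-[3,4-bis(benzyloxy)phenyl]-2H-chromen-6-yl}-2H-chromene | O(Cc5ccccc5)c1ccc([C@H]2Oc3c(ccc(OCc5ccccc5)c3OCc5ccccc5)C(c3cc4c(c(OCc5ccccc5)c3OCc5ccccc5)O[C@H](c3ccc(OCc5ccccc5)c(OCc5ccccc5)c3)C=C4)=C2)cc1OCc5ccccc5 | intermediate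

15 | bis(alkylborane): BH2 on C3 of each pyran ring, trans to the C2 aryl; H on C4 on the same face as boron | O(Cc5ccccc5)c1ccc([C@H]2Oc3c(ccc(OCc5ccccc5)c3OCc5ccccc5)[C@@H](c3cc4c(c(OCc5ccccc5)c3OCc5ccccc5)O[C@H](c3ccc(OCc5ccccc5)c(OCc5ccccc5)c3)[C@@H](B)C4)[C@@H]2B)cc1OCc5ccccc5 | intermediate (not isolated)

16 | (2R,3S,4S)-7,8-bis(benzyloxy)-2-[3,4-bis(benzyloxy)phenyl]-4-{(2R,3S)-7,8-bis(benzyloxy)-2-[3,4-bis(benzyloxy)phenyl]-3-hydroxychroman-6-yl}chroman-3-ol (all-trans upper unit; same geometry as 17) | O(Cc5ccccc5)c1ccc([C@H]2Oc3c(ccc(OCc5ccccc5)c3OCc5ccccc5)[C@@H](c3cc4c(c(OCc5ccccc5)c3OCc5ccccc5)O[C@H](c3ccc(OCc5ccccc5)c(OCc5ccccc5)c3)[C@@H](O)C4)[C@@H]2O)cc1OCc5ccccc5 | intermediate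

17 | (2R,3S,4R)-2-(3,4-dihydroxyphenyl)-4-[(2R,3S)-2-(3,4-dihydroxyphenyl)-3,7,8-trihydroxychroman-6-yl]chroman-3,7,8-triol, 2,3-trans-3,4-trans, (4α→6)-linked | Oc1ccc([C@H]2Oc3c(ccc(O)c3O)[C@@H](c3cc4c(c(O)c3O)O[C@H](c3ccc(O)c(O)c3)[C@@H](O)C4)[C@@H]2O)cc1O | target

**Totals**

- Total steps: 9.
- Longest linear sequence: 8 (steps 1, 3, 4, 5, 6, 7, 8, 9).

**Three steps most likely to fail**

Step 7 (the proposed new step). The risks are:
- unequal or low selectivity at one of the two closures;
- loss of selectivity through reversible C2–O ionisation of the very electron-rich chromenes;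
- Friedel–Crafts closure of the triarylallyl cation to an indene;
- a para-quinone methide resting state on the lower ring.

Fallback, known chemistry: set out from tetraol 12 and cyclise it with an achiral acid (pyridinium p-toluenesulfonate, 10 mol%, CH2Cl2, 0 °C). This long-known cyclodehydration of 2-(1-hydroxyallyl)phenols gives the bis(2H-chromene) as the statistical mixture of four stereoisomers F4. The like and unlike pairs are separated on silica, and the (2S,2S) isomer is then isolated by preparative chromatography on an amylose tris(3,5-dimethylphenylcarbamate) stationary phase. The theoretical yield is at most one quarter. The route is rejoined at 14.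

Step 6 (polyanion union). The risks are:
- poor solubility of the trilithio species;
- slow bromine–lithium exchange on the phenoxide-bearing ring;
- 1,4-addition to the deactivated phenoxide enone;
- premature cyclisation of 7 or 12 to racemic chromenes on handling.

Fallback: set out from 7 and 4 and mask the acidic groups first. TESCl/imidazole in DMF converts 7 into its bis(triethylsilyl) ether F1 and 4 into the chalcone triethylsilyl ether F2. F1 is lithiated with t-BuLi (2 equiv, THF, −78 °C) and added to F2 to give the tris(triethylsilyl) tertiary carbinol F3. Desilylation with Bu4NF in THF at 0 °C (basic throughout) returns to tetraol 12. This costs two extra operations.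

Step 8 (double hydroboration). The risks are:
- slow or unselective reaction of the hindered trisubstituted alkene of ring C;
- ring opening by elimination of the β-aryloxy borane;
- some boron at C4 of ring F.

Fallback: set out from 14 and use a copper-catalysed syn-borylation–protonation instead of free borane: CuCl (10 mol%), Xantphos, NaOt-Bu, B2pin2, MeOH, THF, 25 °C. Boron goes to C3 anti to the C2 aryl, and the benzylic C–Cu bond is protonated with retention, which gives the 3,3'-bis(pinacolboronate) F5. Oxidation with NaBO3·4H2O in THF/H2O returns to 16 with the same all-trans outcome.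

**Further compounds**

F1 | step 6 | racemic bis(triethylsilyl) ether of 7 (O-silylated carbinol and phenol) | CC[Si](CC)(CC)OC(/C=C/c1ccc(OCc2ccccc2)c(OCc2ccccc2)c1)c1cc(Br)c(OCc2ccccc2)c(OCc2ccccc2)c1O[Si](CC)(CC)CC

F2 | step 6 | triethylsilyl ether of chalcone 4 | O=C(/C=C/c1ccc(OCc2ccccc2)c(OCc2ccccc2)c1)c1ccc(OCc2ccccc2)c(OCc2ccccc2)c1O[Si](CC)(CC)CC

F3 | step 6 | tris(triethylsilyl) ether of tetraol 12 with free tertiary carbinol (stereoisomer mixture) | OC(/C=C/c1ccc(OCc2ccccc2)c(OCc2ccccc2)c1)(c1ccc(OCc2ccccc2)c(OCc2ccccc2)c1O[Si](CC)(CC)CC)c1cc(C(O[Si](CC)(CC)CC)/C=C/c2ccc(OCc3ccccc3)c(OCc3ccccc3)c2)c(O[Si](CC)(CC)CC)c(OCc2ccccc2)c1OCc2ccccc2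

F4 | step 7 | bis(2H-chromene) of the constitution of 14 as the mixture of four stereoisomers at the two C2 centres | O(Cc5ccccc5)c1ccc(C2Oc3c(ccc(OCc5ccccc5)c3OCc5ccccc5)C(c3cc4c(c(OCc5ccccc5)c3OCc5ccccc5)OC(c3ccc(OCc5ccccc5)c(OCc5ccccc5)c3)C=C4)=C2)cc1OCc5ccccc5

F5 | step 8 | 3,3'-bis(pinacolboronate) analogue of 16 (Bpin in place of each 3-OH, same configuration) | O(Cc5ccccc5)c1ccc([C@H]2Oc3c(ccc(OCc5ccccc5)c3OCc5ccccc5)[C@@H](c3cc4c(c(OCc5ccccc5)c3OCc5ccccc5)O[C@H](c3ccc(OCc5ccccc5)c(OCc5ccccc5)c3)[C@@H](B6OC(C)(C)C(C)(C)O6)C4)[C@@H]2B6OC(C)(C)C(C)(C)O6)cc1OCc5ccccc5
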